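**Retrosynthetic overview**
1. Sequoiaflavone comes from its penta-O-benzyl ether by one global hydrogenolysis; the 7-OMe group is carried from the start.
2. The pyranone (ring C) of the methoxy-bearing flavone (unit 1) comes from a 2′-hydroxychalcone by I2/DMSO oxidative cyclisation. The chalcone comes from the key intermolecular Claisen–Schmidt aldol condensation of a flavonyl benzaldehyde with a phloroacetophenone-derived methyl ketone.
3. The flavonyl benzaldehyde comes from Suzuki coupling of an 8-iodoflavone (unit 2) with a formylaryl pinacol boronate, which sets the C3′–C8 biaryl bond.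
4. The 8-iodoflavone comes from a first Claisen–Schmidt aldol/oxidative cyclisation pair between an ortho-iodinated phloroacetophenone dibenzyl ether and 4-(benzyloxy)benzaldehyde.
5. Ring order: pyranone of unit 2, then the biaryl bond, then pyranone of unit 1; all four benzene rings are bought.

Assumption: the target SMILES has no stereocentre and no axial descriptor, and the biaryl axis is treated as not configurationally fixed, so the compound is made as the single achiral constitution drawn. The non-isolated aldol adducts and flavanones are racemic and lose their stereocentre in the same flask, so their SMILES carry no descriptor.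

**Route**

Step 1
Reactants: 1 2′,4′,6′-trihydroxyacetophenone (used as the monohydrate)
Product: 2 1-[2,4-bis(benzyloxy)-6-hydroxyphenyl]ethanone
Conditions: BnBr (2.1 equiv), K2CO3 (2.2 equiv), DMF, rt, 16 h
Reagents that add atoms: benzyl bromide, BrCc1ccccc1
Why: Williamson etherification stops at the bis-ether because the last hydroxyl is hydrogen-bonded to the acetyl carbonyl and is much less nucleophilic.

Step 2
Reactants: 2 1-[2,4-bis(benzyloxy)-6-hydroxyphenyl]ethanone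
Product: 3 1-[4,6-bis(benzyloxy)-2-hydroxy-3-iodophenyl]ethanone
Conditions: BnMe3N·ICl2 (1.05 equiv), NaHCO3, CH2Cl2/MeOH, rt
Reagents that add atoms: benzyltrimethylammonium dichloroiodate, C[N+](C)(C)Cc1ccccc1.Cl[I-]Cl
Why: Electrophilic aromatic iodination of the phloroglucinol ring is directed ortho to the free phenol (C3), as established for the dimethyl ether analogue, and mono-iodination is secured by stoichiometry.

Step 3
Reactants: 3 1-[4,6-bis(benzyloxy)-2-hydroxy-3-iodophenyl]ethanone; 4 4-(benzyloxy)benzaldehyde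
Product: 6 (E)-1-[4,6-bis(benzyloxy)-2-hydroxy-3-iodophenyl]-3-[4-(benzyloxy)phenyl]prop-2-en-1-one, via racemic aldol adduct 5 (not isolated)
Conditions: KOH (50% aq., excess), EtOH/THF, rt, 36 h; then dil. HCl
Reagents that add atoms: none
Why: Claisen–Schmidt aldol condensation between the only enolisable ketone and a non-enolisable aldehyde, followed by E1cB dehydration of 5 to the thermodynamically favoured (E)-enone; the aryl iodide and benzyl ethers are inert to hydroxide.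

Step 4
Reactants: 6 (E)-1-[4,6-bis(benzyloxy)-2-hydroxy-3-iodophenyl]-3-[4-(benzyloxy)phenyl]prop-2-en-1-one
Product: 8 5,7-bis(benzyloxy)-2-[4-(benzyloxy)phenyl]-8-iodo-4H-chromen-4-one, via racemic flavanone 7 (not isolated)
Conditions: I2 (10 mol %), DMSO, 120 °C, 3 h; aq. Na2S2O3 wash
Reagents that add atoms: none
Why: Iodine-catalysed oxidative cyclisation (oxa-Michael closure to flavanone 7, then dehydrogenation with DMSO as terminal oxidant); only one phenol is free, so the iodine must end at C8 of the flavone.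

Step 5
Reactants: 9 3-bromo-4-hydroxybenzaldehyde
Product: 10 4-(benzyloxy)-3-bromobenzaldehyde
Conditions: BnBr (1.1 equiv), K2CO3 (1.5 equiv), DMF, rt
Reagents that add atoms: benzyl bromide, BrCc1ccccc1
Why: Simple Williamson etherification of an acidic para-formyl phenol, which leaves the aldehyde and the aryl bromide untouched.

Step 6
Reactants: 10 4-(benzyloxy)-3-bromobenzaldehyde
Product: 11 4-(benzyloxy)-3-(4,4,5,5-tetramethyl-1,3,2-dioxaborolan-2-yl)benzaldehyde
Conditions: B2pin2 (1.2 equiv), KOAc (3 equiv), PdCl2(dppf) (3 mol %; dppf = 1,1′-bis(diphenylphosphino)ferrocene), 1,4-dioxane, 90 °C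
Reagents that add atoms: bis(pinacolato)diboron, CC1(C)OB(OC1(C)C)B1OC(C)(C)C(C)(C)O1
Why: Miyaura borylation of an aryl bromide tolerates aldehydes and ethers, and the weak base KOAc prevents homocoupling.

Step 7
Reactants: 8 5,7-bis(benzyloxy)-2-[4-(benzyloxy)phenyl]-8-iodo-4H-chromen-4-one; 11 4-(benzyloxy)-3-(4,4,5,5-tetramethyl-1,3,2-dioxaborolan-2-yl)benzaldehyde
Product: 12 4-(benzyloxy)-3-{5,7-bis(benzyloxy)-2-[4-(benzyloxy)phenyl]-4-oxo-4H-chromen-8-yl}benzaldehyde
Conditions: Pd(OAc)2 (5 mol %), SPhos (2-dicyclohexylphosphino-2′,6′-dimethoxybiphenyl, 10 mol %), K3PO4 (3 equiv), toluene/H2O (10:1), 90 °C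
Reagents that add atoms: none
Why: Suzuki–Miyaura coupling of the aryl iodide with the boronate under a bulky biarylphosphine ligand (zerovalent palladium formed in situ) builds the tri-ortho-substituted biaryl bond; the aldehyde and flavone are stable to aqueous phosphate.

Step 8
Reactants: 1 2′,4′,6′-trihydroxyacetophenone
Product: 13 1-(2,6-dihydroxy-4-methoxyphenyl)ethanone
Conditions: Me2SO4 (1.0 equiv), K2CO3 (1.0 equiv), acetone, reflux, 4 h
Reagents that add atoms: dimethyl sulfate, COS(=O)(=O)OC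
Why: Selective O-methylation (Williamson type) of the para hydroxyl, the only one not hydrogen-bonded to the carbonyl and the most acidic; the dimethyl ether by-product is removed by chromatography.

Step 9
Reactants: 13 1-(2,6-dihydroxy-4-methoxyphenyl)ethanone
Product: 14 1-[2-(benzyloxy)-6-hydroxy-4-methoxyphenyl]ethanone
Conditions: BnBr (1.05 equiv), K2CO3 (1.2 equiv), acetone, reflux
Reagents that add atoms: benzyl bromide, BrCc1ccccc1
Why: Williamson mono-benzylation; after the first ether forms, the remaining hydroxyl is strongly chelated to the carbonyl and resists alkylation.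

Step 10
Reactants: 12 4-(benzyloxy)-3-{5,7-bis(benzyloxy)-2-[4-(benzyloxy)phenyl]-4-oxo-4H-chromen-8-yl}benzaldehyde; 14 1-[2-(benzyloxy)-6-hydroxy-4-methoxyphenyl]ethanone
Product: 16 (E)-1-[2-(benzyloxy)-6-hydroxy-4-methoxyphenyl]-3-(4-(benzyloxy)-3-{5,7-bis(benzyloxy)-2-[4-(benzyloxy)phenyl]-4-oxo-4H-chromen-8-yl}phenyl)prop-2-en-1-one, via racemic aldol adduct 15 (not isolated)
Conditions: KOH (10 equiv), EtOH/THF (1:1), rt, 48 h; then cold dil. HCl
Reagents that add atoms: none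
Why: Key intermolecular Claisen–Schmidt aldol condensation: the enolate of 14 adds to the aryl aldehyde of 12, the only strongly electrophilic carbonyl, and adduct 15 dehydrates by E1cB to the (E)-chalcone; the fully O-protected flavone tolerates hydroxide at room temperature and can only re-close to itself on acidification.

Step 11
Reactants: 16 (E)-1-[2-(benzyloxy)-6-hydroxy-4-methoxyphenyl]-3-(4-(benzyloxy)-3-{5,7-bis(benzyloxy)-2-[4-(benzyloxy)phenyl]-4-oxo-4H-chromen-8-yl}phenyl)prop-2-en-1-one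
Product: 18 5,7-bis(benzyloxy)-8-{2-(benzyloxy)-5-[5-(benzyloxy)-7-methoxy-4-oxo-4H-chromen-2-yl]phenyl}-2-[4-(benzyloxy)phenyl]-4H-chromen-4-one, via racemic flavanone 17 (not isolated)
Conditions: I2 (10 mol %), DMSO, 120 °C, 3 h; aq. Na2S2O3 wash
Reagents that add atoms: none
Why: Iodine-catalysed oxidative cyclisation of the 2′-hydroxychalcone through flavanone 17 with DMSO as oxidant; the single free phenol fixes the 5-benzyloxy-7-methoxy pattern of the new flavone.

Step 12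
Reactants: 18 5,7-bis(benzyloxy)-8-{2-(benzyloxy)-5-[5-(benzyloxy)-7-methoxy-4-oxo-4H-chromen-2-yl]phenyl}-2-[4-(benzyloxy)phenyl]-4H-chromen-4-one
Product: 19 sequoiaflavone, 5,7-dihydroxy-8-[2-hydroxy-5-(5-hydroxy-7-methoxy-4-oxo-4H-chromen-2-yl)phenyl]-2-(4-hydroxyphenyl)-4H-chromen-4-one
Conditions: H2 (1 atm), Pd/C (10 wt % palladium on carbon), THF/MeOH (1:1), rt, 16 h
Reagents that add atoms: none
Why: Catalytic hydrogenolysis cleaves all five aryl benzyl ethers, while the aryl methyl ether and the flavone C2–C3 double bond are stable at 1 atm and room temperature; no stereocentre exists in the product.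

**Compound list**
1 | 2′,4′,6′-trihydroxyacetophenone | CC(=O)c1c(O)cc(O)cc1O | starting material
2 | 1-[2,4-bis(benzyloxy)-6-hydroxyphenyl]ethanone | CC(=O)c1c(O)cc(OCc2ccccc2)cc1OCc1ccccc1 | intermediate
3 | 1-[4,6-bis(benzyloxy)-2-hydroxy-3-iodophenyl]ethanone | CC(=O)c1c(O)c(I)c(OCc2ccccc2)cc1OCc1ccccc1 | intermediate
4 | 4-(benzyloxy)benzaldehyde | O=Cc1ccc(OCc2ccccc2)cc1 | starting material
5 | racemic 1-[4,6-bis(benzyloxy)-2-hydroxy-3-iodophenyl]-3-[4-(benzyloxy)phenyl]-3-hydroxypropan-1-one | O=C(CC(O)c1ccc(OCc2ccccc2)cc1)c1c(O)c(I)c(OCc2ccccc2)cc1OCc1ccccc1 | intermediate (not isolated)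
6 | (E)-1-[4,6-bis(benzyloxy)-2-hydroxy-3-iodophenyl]-3-[4-(benzyloxy)phenyl]prop-2-en-1-one | O=C(/C=C/c1ccc(OCc2ccccc2)cc1)c1c(O)c(I)c(OCc2ccccc2)cc1OCc1ccccc1 | intermediate
7 | racemic 5,7-bis(benzyloxy)-2-[4-(benzyloxy)phenyl]-8-iodochroman-4-one | O=C1CC(c2ccc(OCc3ccccc3)cc2)Oc2c(I)c(OCc3ccccc3)cc(OCc3ccccc3)c21 | intermediate (not isolated)
8 | 5,7-bis(benzyloxy)-2-[4-(benzyloxy)phenyl]-8-iodo-4H-chromen-4-one | O=c1cc(-c2ccc(OCc3ccccc3)cc2)oc2c(I)c(OCc3ccccc3)cc(OCc3ccccc3)c12 | intermediate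
9 | 3-bromo-4-hydroxybenzaldehyde | O=Cc1ccc(O)c(Br)c1 | starting material
10 | 4-(benzyloxy)-3-bromobenzaldehyde | O=Cc1ccc(OCc2ccccc2)c(Br)c1 | intermediate
11 | 4-(benzyloxy)-3-(4,4,5,5-tetramethyl-1,3,2-dioxaborolan-2-yl)benzaldehyde | O=Cc1ccc(OCc2ccccc2)c(B2OC(C)(C)C(C)(C)O2)c1 | intermediate
12 | 4-(benzyloxy)-3-{5,7-bis(benzyloxy)-2-[4-(benzyloxy)phenyl]-4-oxo-4H-chromen-8-yl}benzaldehyde | O=Cc1ccc(OCc2ccccc2)c(-c2c(OCc3ccccc3)cc(OCc3ccccc3)c3c(=O)cc(-c4ccc(OCc5ccccc5)cc4)oc23)c1 | intermediate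
13 | 1-(2,6-dihydroxy-4-methoxyphenyl)ethanone | CC(=O)c1c(O)cc(OC)cc1O | intermediate
14 | 1-[2-(benzyloxy)-6-hydroxy-4-methoxyphenyl]ethanone | CC(=O)c1c(O)cc(OC)cc1OCc1ccccc1 | intermediate
15 | racemic 1-[2-(benzyloxy)-6-hydroxy-4-methoxyphenyl]-3-(4-(benzyloxy)-3-{5,7-bis(benzyloxy)-2-[4-(benzyloxy)phenyl]-4-oxo-4H-chromen-8-yl}phenyl)-3-hydroxypropan-1-one | COc1cc(O)c(C(=O)CC(O)c2ccc(OCc3ccccc3)c(-c3c(OCc4ccccc4)cc(OCc4ccccc4)c4c(=O)cc(-c5ccc(OCc6ccccc6)cc5)oc34)c2)c(OCc2ccccc2)c1 | intermediate (not isolated)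
16 | (E)-1-[2-(benzyloxy)-6-hydroxy-4-methoxyphenyl]-3-(4-(benzyloxy)-3-{5,7-bis(benzyloxy)-2-[4-(benzyloxy)phenyl]-4-oxo-4H-chromen-8-yl}phenyl)prop-2-en-1-one | COc1cc(O)c(C(=O)/C=C/c2ccc(OCc3ccccc3)c(-c3c(OCc4ccccc4)cc(OCc4ccccc4)c4c(=O)cc(-c5ccc(OCc6ccccc6)cc5)oc34)c2)c(OCc2ccccc2)c1 | intermediate
17 | racemic 5,7-bis(benzyloxy)-8-{2-(benzyloxy)-5-[5-(benzyloxy)-7-methoxy-4-oxochroman-2-yl]phenyl}-2-[4-(benzyloxy)phenyl]-4H-chromen-4-one | COc1cc(OCc2ccccc2)c2c(c1)OC(c1ccc(OCc3ccccc3)c(-c3c(OCc4ccccc4)cc(OCc4ccccc4)c4c(=O)cc(-c5ccc(OCc6ccccc6)cc5)oc34)c1)CC2=O | intermediate (not isolated)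
18 | 5,7-bis(benzyloxy)-8-{2-(benzyloxy)-5-[5-(benzyloxy)-7-methoxy-4-oxo-4H-chromen-2-yl]phenyl}-2-[4-(benzyloxy)phenyl]-4H-chromen-4-one | COc1cc(OCc2ccccc2)c2c(=O)cc(-c3ccc(OCc4ccccc4)c(-c4c(OCc5ccccc5)cc(OCc5ccccc5)c5c(=O)cc(-c6ccc(OCc7ccccc7)cc6)oc45)c3)oc2c1 | intermediate
19 | sequoiaflavone, 5,7-dihydroxy-8-[2-hydroxy-5-(5-hydroxy-7-methoxy-4-oxo-4H-chromen-2-yl)phenyl]-2-(4-hydroxyphenyl)-4H-chromen-4-one | COc1cc(O)c2c(=O)cc(-c3ccc(O)c(-c4c(O)cc(O)c5c(=O)cc(-c6ccc(O)cc6)oc45)c3)oc2c1 | target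

**Summary**
Total step count: 12.
Longest linear sequence: 8 steps (1 → 2 → 3 → 6 → 8 → 12 → 16 → 18 → 19, that is steps 1, 2, 3, 4, 7, 10, 11 and 12).

The three steps most likely to fail:

Step 4 (oxidative cyclisation of the iodinated chalcone). The risk is acid-mediated loss of the electron-rich aryl iodide or of the peri benzyl ether at 120 °C. The fallback sets out from 3 and comes back at 8, bypassing chalcone 6 and any oxidant. Compound 3 is treated with LiN(SiMe3)2 (3.5 equiv, THF, −78 °C) and then 4-(benzyloxy)benzoyl chloride. This intermolecular Claisen-type C-aroylation of the ketone enolate gives the β-diketone 1-[4,6-bis(benzyloxy)-2-hydroxy-3-iodophenyl]-3-[4-(benzyloxy)phenyl]propane-1,3-dione F1. Cyclodehydration with catalytic TsOH·H2O in toluene at 90 °C then closes the pyranone to 8.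

Step 7 (hindered Suzuki coupling). The risk is slow coupling at the di-ortho-substituted C8 with protodeboronation of 11. The fallback sets out from 8 and comes back at 12 with the polarity reversed. Miyaura borylation of 8 (B2pin2, KOAc, PdCl2(dppf), DMSO, 80 °C) gives the flavone boronate 5,7-bis(benzyloxy)-2-[4-(benzyloxy)phenyl]-8-(4,4,5,5-tetramethyl-1,3,2-dioxaborolan-2-yl)-4H-chromen-4-one F2. This is coupled with bromide 10 (Pd(OAc)2, SPhos, K3PO4, toluene/H2O, 90 °C) to give 12.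

Step 10 (key aldol on the flavone-bearing aldehyde). The risk is poor solubility of 12 and hydroxide attack on its pyranone during the long reaction. The fallback sets out from 14 (with 10) and comes back at 18; it runs the aldol on the small partners first and joins the two flavones afterwards.
- Claisen–Schmidt condensation of 14 with 10 (KOH, EtOH, rt) gives the chalcone (E)-1-[2-(benzyloxy)-6-hydroxy-4-methoxyphenyl]-3-[4-(benzyloxy)-3-bromophenyl]prop-2-en-1-one F3.
- I2/DMSO cyclisation at 120 °C gives the bromoflavone 5-(benzyloxy)-2-[4-(benzyloxy)-3-bromophenyl]-7-methoxy-4H-chromen-4-one F4.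
- Miyaura borylation (B2pin2, KOAc, PdCl2(dppf), dioxane, 90 °C) gives the boronate 5-(benzyloxy)-2-[4-(benzyloxy)-3-(4,4,5,5-tetramethyl-1,3,2-dioxaborolan-2-yl)phenyl]-7-methoxy-4H-chromen-4-one F5.
- Suzuki coupling of this boronate with iodide 8 (Pd(OAc)2, SPhos, K3PO4, toluene/H2O, 90 °C) gives 18 directly.

**Further compounds**
F1 | step 4 | 1-[4,6-bis(benzyloxy)-2-hydroxy-3-iodophenyl]-3-[4-(benzyloxy)phenyl]propane-1,3-dione | O=C(CC(=O)c1ccc(OCc2ccccc2)cc1)c1c(O)c(I)c(OCc2ccccc2)cc1OCc1ccccc1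
F2 | step 7 | 5,7-bis(benzyloxy)-2-[4-(benzyloxy)phenyl]-8-(4,4,5,5-tetramethyl-1,3,2-dioxaborolan-2-yl)-4H-chromen-4-one | O=c1cc(-c2ccc(OCc3ccccc3)cc2)oc2c(B3OC(C)(C)C(C)(C)O3)c(OCc3ccccc3)cc(OCc3ccccc3)c12
F3 | step 10 | (E)-1-[2-(benzyloxy)-6-hydroxy-4-methoxyphenyl]-3-[4-(benzyloxy)-3-bromophenyl]prop-2-en-1-one | COc1cc(O)c(C(=O)/C=C/c2ccc(OCc3ccccc3)c(Br)c2)c(OCc2ccccc2)c1
F4 | step 10 | 5-(benzyloxy)-2-[4-(benzyloxy)-3-bromophenyl]-7-methoxy-4H-chromen-4-one | COc1cc(OCc2ccccc2)c2c(=O)cc(-c3ccc(OCc4ccccc4)c(Br)c3)oc2c1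
F5 | step 10 | 5-(benzyloxy)-2-[4-(benzyloxy)-3-(4,4,5,5-tetramethyl-1,3,2-dioxaborolan-2-yl)phenyl]-7-methoxy-4H-chromen-4-one | COc1cc(OCc2ccccc2)c2c(=O)cc(-c3ccc(OCc4ccccc4)c(B4OC(C)(C)C(C)(C)O4)c3)oc2c1
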